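The oxirane ring (O, C8, C9) is taken apart at C8–C9 and C9–O. C9 bears only hydrogens, so it can come from a one-carbon ylide: dimethyloxosulfonium methylide adds to the carbonyl of an aryl ketone in which C10 is already attached, and a single catalytic asymmetric operation makes both bonds, closes the three-membered ring and fixes quaternary C8, the sole stereocentre. The precursor is ketone 9, a 1-aryl-2-silyloxyethanone: C10 oxygen as a bulky, non-chelating tert-butyldimethylsilyl ether, the C7 isovalerate already installed, and the phenol masked as an allyl ether, which ignores the ylide and is removed later without acid or oxidant next to the sensitive benzylic oxirane.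

Key step: step 7

Atom labels: C7 is the benzylic CH2 carrying the isovalerate, C8 the quaternary oxirane carbon, C9 the oxirane CH2 and C10 the CH2 carrying the acetate.

Assumption: how LaLi3(binaphthoxide)3 discriminates the faces of an α-silyloxymethyl aryl ketone cannot be read off from the methyl ketone series; the binaphthoxide enantiomer is taken to be the one that delivers the drawn oxirane, as judged from the first run.

Step 1
Reactants: 1 methyl 3-hydroxy-4-iodobenzoate
Product: 2 methyl 4-iodo-3-(prop-2-enyloxy)benzoate
Conditions: allyl bromide, K2CO3, DMF, rt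
Reagents that add atoms: allyl bromide (3-bromoprop-1-ene), C=CCBr
Why: Williamson etherification, in which the phenoxide formed by K2CO3 is the only nucleophile and displaces bromide from the reactive allylic halide.

Step 2
Reactants: 2 methyl 4-iodo-3-(prop-2-enyloxy)benzoate
Product: 3 [4-iodo-3-(prop-2-enyloxy)phenyl]methanol
Conditions: iBu2AlH, CH2Cl2, −78 to 0 °C; aq. KNaC4H4O6
Reagents that add atoms: none
Why: Hydride reduction of the methyl ester to the benzylic alcohol at low temperature should leave the aryl iodide and the allyl ether untouched.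

Step 3
Reactants: 3 [4-iodo-3-(prop-2-enyloxy)phenyl]methanol
Product: 4 [4-iodo-3-(prop-2-enyloxy)phenyl]methyl 3-methylbutanoate
Conditions: isovaleryl chloride, Et3N, DMAP (cat.), CH2Cl2, 0 °C
Reagents that add atoms: 3-methylbutanoyl chloride, CC(C)CC(Cl)=O
Why: Nucleophile-catalysed O-acylation of the only hydroxyl group installs the C7 isovalerate, which needs no further protection for the rest of the route.

Step 4
Reactants: 5 methyl glycolate
Product: 6 methyl 2-[(tert-butyldimethylsilyl)oxy]acetate
Conditions: TBSCl, imidazole, DMF, rt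
Reagents that add atoms: tert-butyldimethylsilyl chloride, CC(C)(C)[Si](C)(C)Cl
Why: Imidazole-promoted silylation of the primary alcohol gives a hindered silyl ether that should survive the organomagnesium and ylide steps.

Step 5
Reactants: 6 methyl 2-[(tert-butyldimethylsilyl)oxy]acetate
Product: 7 2-[(tert-butyldimethylsilyl)oxy]-N-methoxy-N-methylacetamide
Conditions: MeNH(OMe)·HCl, iPrMgCl, THF, −20 °C
Reagents that add atoms: N,O-dimethylhydroxylamine hydrochloride, CNOC.Cl
Why: The chloromagnesium amide of N,O-dimethylhydroxylamine, formed in the flask, converts the methyl ester directly into the Weinreb amide by ester aminolysis.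

Step 6
Reactants: 4 [4-iodo-3-(prop-2-enyloxy)phenyl]methyl 3-methylbutanoate; 7 2-[(tert-butyldimethylsilyl)oxy]-N-methoxy-N-methylacetamide
Product: 9 [4-[2-[(tert-butyldimethylsilyl)oxy]acetyl]-3-(prop-2-enyloxy)phenyl]methyl 3-methylbutanoate, via arylmagnesium chloride 8 (not isolated)
Conditions: iPrMgCl·LiCl, THF, −20 °C; then 7, −20 to 0 °C; aq. NH4Cl
Reagents that add atoms: none
Why: Iodine–magnesium exchange with the LiCl-activated Grignard reagent is faster at −20 °C than addition of either organomagnesium to the isovalerate, and the Weinreb ketone synthesis stops at the ketone because the chelated adduct persists until the quench.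

Step 7
Reactants: 9 [4-[2-[(tert-butyldimethylsilyl)oxy]acetyl]-3-(prop-2-enyloxy)phenyl]methyl 3-methylbutanoate; 10 trimethylsulfoxonium iodide
Product: 13 [4-[(2R)-2-[[(tert-butyldimethylsilyl)oxy]methyl]oxiran-2-yl]-3-(prop-2-enyloxy)phenyl]methyl 3-methylbutanoate, via dimethyloxosulfonium methylide 11 (not isolated), via alkoxide sulfoxonium betaine 12 (not isolated)
Conditions: 10, NaH, THF, reflux; then 9, the appropriate enantiomer of LaLi3(binaphthoxide)3 (5 mol %), [2,4,6-(MeO)3C6H2]3P=O (5 mol %), 5 Å molecular sieves, THF, rt
Reagents that add atoms: none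
Why: Ketone 9 is activated by coordination of its carbonyl oxygen to lanthanum, and ylide 11, positioned by a lithium naphthoxide arm and the phosphine oxide, attacks the carbonyl carbon; this addition forms C8–C9, gives betaine 12 and fixes the configuration. The alkoxide oxygen of 12 then displaces dimethyl sulfoxide from C9 in a 3-exo-tet closure that forms C9–O and the oxirane. The closest known reaction type is the catalytic asymmetric Corey–Chaykovsky epoxidation of aryl and alkyl methyl ketones with LaLi3(binaphthoxide)3 and a triarylphosphine oxide, applied here to an aryl ketone whose small flank is CH2OSi in place of CH3. C8 is the only new stereocentre (C9 keeps two hydrogens, so diastereoselectivity is not an issue) and is set by the catalyst: the CH2 group has to reach the Re face of the carbonyl (priorities O > CH2OSi > aryl) to give the (R)-oxirane, and the binaphthol antipode is chosen accordingly. The step needs this enantioface selection and chemoselectivity for the ketone. The first should come from the size contrast between the twisted ortho-allyloxyaryl group and the CH2O arm, whose bulky silyl group sits one atom further out and blocks two-point chelation of lanthanum, and the second from the fact that a stabilised sulfoxonium ylide adds to ketones far faster than to alkyl esters while the substrate holds no Michael acceptor.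

Step 8
Reactants: 13 [4-[(2R)-2-[[(tert-butyldimethylsilyl)oxy]methyl]oxiran-2-yl]-3-(prop-2-enyloxy)phenyl]methyl 3-methylbutanoate
Product: 14 [4-[(2S)-2-(hydroxymethyl)oxiran-2-yl]-3-(prop-2-enyloxy)phenyl]methyl 3-methylbutanoate
Conditions: Bu4NF, AcOH, THF, 0 °C
Reagents that add atoms: none
Why: Fluoride-induced desilylation, buffered with AcOH so that no free alkoxide attacks the esters or the oxirane; a Payne rearrangement would be degenerate here and return the same enantiomer, and the change of descriptor from R to S reflects only the CIP priorities.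

Step 9
Reactants: 14 [4-[(2S)-2-(hydroxymethyl)oxiran-2-yl]-3-(prop-2-enyloxy)phenyl]methyl 3-methylbutanoate
Product: 15 [4-[(2R)-2-(acetoxymethyl)oxiran-2-yl]-3-(prop-2-enyloxy)phenyl]methyl 3-methylbutanoate
Conditions: Ac2O, pyridine, DMAP (cat.), CH2Cl2, 0 °C
Reagents that add atoms: acetic anhydride, CC(=O)OC(C)=O
Why: Base-catalysed acetylation of the primary alcohol is fast at 0 °C, and the mildly basic medium should not harm the oxirane or the other esters.

Step 10
Reactants: 15 [4-[(2R)-2-(acetoxymethyl)oxiran-2-yl]-3-(prop-2-enyloxy)phenyl]methyl 3-methylbutanoate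
Product: 16 [4-[(2R)-2-(acetoxymethyl)oxiran-2-yl]-3-hydroxyphenyl]methyl 3-methylbutanoate
Conditions: Pd(PPh3)4 (5 mol %), morpholine, THF, rt
Reagents that add atoms: none
Why: Tsuji–Trost deallylation, in which zerovalent palladium ionises the aryl allyl ether to a π-allyl complex and phenoxide and morpholine traps the allyl fragment, under neutral conditions that should spare the non-allylic esters and the hindered quaternary oxirane; the phenol is carried on at once.

Step 11
Reactants: 16 [4-[(2R)-2-(acetoxymethyl)oxiran-2-yl]-3-hydroxyphenyl]methyl 3-methylbutanoate; 17 angelic acid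
Product: 19 [2-[(2R)-2-(acetoxymethyl)oxiran-2-yl]-5-[(3-methylbutanoyloxy)methyl]phenyl] (Z)-2-methylbut-2-enoate (target), via mixed anhydride 18 (not isolated)
Conditions: 17, 2,4,6-Cl3C6H2COCl, Et3N, toluene, rt; then 16, Et3N, toluene, 0 °C to rt
Reagents that add atoms: none
Why: Yamaguchi esterification, in which the phenoxide attacks the less hindered angeloyl carbonyl of mixed anhydride 18; working without DMAP and at or below room temperature should keep the (Z)-alkene from isomerising to the tiglate and leave the oxirane intact.

Compound list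
1 | methyl 3-hydroxy-4-iodobenzoate | COC(=O)c1ccc(I)c(O)c1 | starting material
2 | methyl 4-iodo-3-(prop-2-enyloxy)benzoate | COC(=O)c1ccc(I)c(OCC=C)c1 | intermediate
3 | [4-iodo-3-(prop-2-enyloxy)phenyl]methanol | OCc1ccc(I)c(OCC=C)c1 | intermediate
4 | [4-iodo-3-(prop-2-enyloxy)phenyl]methyl 3-methylbutanoate | CC(C)CC(=O)OCc1ccc(I)c(OCC=C)c1 | intermediate
5 | methyl glycolate (methyl 2-hydroxyacetate) | COC(=O)CO | starting material
6 | methyl 2-[(tert-butyldimethylsilyl)oxy]acetate | COC(=O)CO[Si](C)(C)C(C)(C)C | intermediate
7 | 2-[(tert-butyldimethylsilyl)oxy]-N-methoxy-N-methylacetamide | CON(C)C(=O)CO[Si](C)(C)C(C)(C)C | intermediate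
8 | [4-[(3-methylbutanoyloxy)methyl]-2-(prop-2-enyloxy)phenyl]magnesium chloride (LiCl complex, not isolated) | CC(C)CC(=O)OCc1ccc([Mg]Cl)c(OCC=C)c1 | intermediate
9 | [4-[2-[(tert-butyldimethylsilyl)oxy]acetyl]-3-(prop-2-enyloxy)phenyl]methyl 3-methylbutanoate | O=C(CO[Si](C)(C)C(C)(C)C)c1ccc(COC(=O)CC(C)C)cc1OCC=C | intermediate
10 | trimethylsulfoxonium iodide | C[S+](C)(C)=O.[I-] | starting material
11 | dimethyloxosulfonium methylide (not isolated) | C[S+](C)(=O)[CH2-] | intermediate
12 | (S)-configured alkoxide sulfoxonium betaine from addition of 11 to the Re face of 9 (not isolated) | C[S+](C)(=O)C[C@@]([O-])(CO[Si](C)(C)C(C)(C)C)c1ccc(COC(=O)CC(C)C)cc1OCC=C | intermediate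
13 | [4-[(2R)-2-[[(tert-butyldimethylsilyl)oxy]methyl]oxiran-2-yl]-3-(prop-2-enyloxy)phenyl]methyl 3-methylbutanoate | CC(C)CC(=O)OCc1ccc([C@]2(CO[Si](C)(C)C(C)(C)C)CO2)c(OCC=C)c1 | intermediate
14 | [4-[(2S)-2-(hydroxymethyl)oxiran-2-yl]-3-(prop-2-enyloxy)phenyl]methyl 3-methylbutanoate | CC(C)CC(=O)OCc1ccc([C@]2(CO)CO2)c(OCC=C)c1 | intermediate
15 | [4-[(2R)-2-(acetoxymethyl)oxiran-2-yl]-3-(prop-2-enyloxy)phenyl]methyl 3-methylbutanoate | CC(C)CC(=O)OCc1ccc([C@]2(COC(C)=O)CO2)c(OCC=C)c1 | intermediate
16 | [4-[(2R)-2-(acetoxymethyl)oxiran-2-yl]-3-hydroxyphenyl]methyl 3-methylbutanoate | CC(C)CC(=O)OCc1ccc([C@]2(COC(C)=O)CO2)c(O)c1 | intermediate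
17 | angelic acid [(Z)-2-methylbut-2-enoic acid] | C/C=C(/C)C(=O)O | starting material
18 | (Z)-2-methylbut-2-enoic 2,4,6-trichlorobenzoic anhydride (not isolated) | C/C=C(/C)C(=O)OC(=O)c1c(Cl)cc(Cl)cc1Cl | intermediate
19 | [2-[(2R)-2-(acetoxymethyl)oxiran-2-yl]-5-[(3-methylbutanoyloxy)methyl]phenyl] (Z)-2-methylbut-2-enoate | C/C=C(/C)C(=O)Oc1cc(COC(=O)CC(C)C)ccc1[C@]1(COC(C)=O)CO1 | target

Total step count: 11. Longest linear sequence: 9 steps (steps 1–3 and 6–11); steps 4 and 5 prepare amide 7.

Steps most likely to fail

1. Step 7. The enantioface discrimination may be weak, because the catalyst was tuned for a methyl flank and CH2OSi is closer in size to the twisted aryl group. Turnover may also be slow for the ortho-substituted ketone, so that ylide-induced enolisation competes. Fallback: setting out from ketone 9, Wittig methylenation (Ph3PCH3Br, KOtBu, THF, 0 °C) should give the 1,1-disubstituted alkene [4-[3-[(tert-butyldimethylsilyl)oxy]prop-1-en-2-yl]-3-(prop-2-enyloxy)phenyl]methyl 3-methylbutanoate F1. Bu4NF/AcOH in THF should then free the allylic alcohol [4-(3-hydroxyprop-1-en-2-yl)-3-(prop-2-enyloxy)phenyl]methyl 3-methylbutanoate F2. Sharpless asymmetric epoxidation (Ti(OiPr)4, L-(+)-diethyl tartrate, tBuOOH, 4 Å molecular sieves, CH2Cl2, −20 °C) touches only the allylic-alcohol alkene and not the allyl ether. It should deliver oxygen to the face that L-(+)-tartrate uses to turn allyl alcohol into (S)-glycidol, giving epoxy alcohol 14, where the route is rejoined.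

2. Step 6. The arylmagnesium intermediate may add to the isovalerate of a second molecule before or during the acylation, or the exchange may stall on the electron-rich iodide at the low temperature that the ester demands. Fallback: setting out from alcohol 3, the hydroxyl is first deprotonated with iPrMgCl (1 equiv, THF, −20 °C) and the iodide is then exchanged with iPrMgCl·LiCl. This gives chloromagnesium [4-(chloromagnesio)-3-(prop-2-enyloxy)phenyl]methanolate F3, which carries no ester. Acylation with amide 7 and an NH4Cl quench should give the hydroxy ketone 2-[(tert-butyldimethylsilyl)oxy]-1-[4-(hydroxymethyl)-2-(prop-2-enyloxy)phenyl]ethanone F4, and isovaleryl chloride/pyridine in CH2Cl2 then returns ketone 9.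

3. Step 10. The aryl oxirane may be ionised or isomerised by zerovalent palladium, opened by the amine scavenger, or attacked by the liberated ortho phenol during isolation. Fallback: setting out from allyl ether 15, isomerisation with H2-activated [Ir(cod)(PMePh2)2]PF6 in THF at rt should give the enol ether [4-[(2R)-2-(acetoxymethyl)oxiran-2-yl]-3-[(E)-prop-1-enyloxy]phenyl]methyl 3-methylbutanoate F5. HgCl2/HgO in aqueous acetone (oxymercuration of the enol ether and collapse of the hemiacetal, buffered by HgO, with no palladium and no amine) should then release phenol 16, where the route is rejoined.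

Further compounds
F1 | step 7 | [4-[3-[(tert-butyldimethylsilyl)oxy]prop-1-en-2-yl]-3-(prop-2-enyloxy)phenyl]methyl 3-methylbutanoate | C=C(CO[Si](C)(C)C(C)(C)C)c1ccc(COC(=O)CC(C)C)cc1OCC=C
F2 | step 7 | [4-(3-hydroxyprop-1-en-2-yl)-3-(prop-2-enyloxy)phenyl]methyl 3-methylbutanoate | C=C(CO)c1ccc(COC(=O)CC(C)C)cc1OCC=C
F3 | step 6 | chloromagnesium [4-(chloromagnesio)-3-(prop-2-enyloxy)phenyl]methanolate | Cl[Mg]OCc1ccc([Mg]Cl)c(OCC=C)c1
F4 | step 6 | 2-[(tert-butyldimethylsilyl)oxy]-1-[4-(hydroxymethyl)-2-(prop-2-enyloxy)phenyl]ethanone | O=C(CO[Si](C)(C)C(C)(C)C)c1ccc(CO)cc1OCC=C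
F5 | step 10 | [4-[(2R)-2-(acetoxymethyl)oxiran-2-yl]-3-[(E)-prop-1-enyloxy]phenyl]methyl 3-methylbutanoate | CC(C)CC(=O)OCc1ccc([C@]2(COC(C)=O)CO2)c(O/C=C/C)c1
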